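## Retrosynthetic overview

1. Target 27 is the cyclic peroxy-hemiketal of the δ-hydroperoxy β-keto ester 26, so the 1,2-dioxane is closed last (O2–C3, thermodynamic at C3). 26 comes from acid 22 by malonate homologation, and the C4 methyl from an auxiliary-controlled enolate methylation.
2. The γ-peroxy acyl unit comes from an invertive homo-conjugate addition of H2O2 across the C4–C6 bond of cyclopropyl imide 15, which sets C6.
3. The cyclopropane C4–C5–C6 comes from an asymmetric Simmons–Smith methylene transfer to (E)-allylic alcohol 8, forming C4–C5 and C5–C6 and creating the quaternary centre.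
4. 8 comes from carboalumination/hydroxymethylation of alkyne 5, made from (R)-citronellal (supplies C6–C11, the C8 stereocentre and its methyl) and 6-phenylhex-1-ene.
5. Enabling feature: in the 1,2-dioxane, C5 is an unsubstituted CH2 between C4 (alpha to the hemiketal carbon C3) and the quaternary peroxy carbon C6, so C4–C5–C6 can be carried as a cyclopropane whose C4–C6 bond is polarised by the acyl group on C4. Ring order: cyclopropane (step 5), opened (step 8), 1,2-dioxane (step 13).

Key step: step 5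

Remark on the chemistry: numbering is O1–O2–C3(OH)(CH2CO2Me)–C4(CH3)–C5H2–C6(CH3)(side chain), with C7 and C8 the first two side-chain carbons. C3 equilibrates through the open hydroperoxy ketone, and the (3S) epimer (axial OH) is assumed to be the thermodynamic one. C4 and C6 are not under thermodynamic control (the two alkyl groups on C6 are of like size), so each is set by reagent control.

## Route

Step 1
Reactants: 1 (R)-citronellal; 2 6-phenylhex-1-ene
Product: 3 (3R)-3-methyl-11-phenylundec-6-enal (E/Z mixture)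
Conditions: second-generation Grubbs catalyst (5 mol%), 2 (3 equiv), CH2Cl2, 40 °C
Reagents that add atoms: none
Why: Olefin cross-metathesis of the prenyl-type trisubstituted alkene with a terminal alkene should be driven by loss of volatile 2-methylpropene, and the chiral-pool stereocentre (later C8) is not touched.

Step 2
Reactants: 3 (3R)-3-methyl-11-phenylundec-6-enal
Product: 4 (3R)-3-methyl-11-phenylundecanal
Conditions: H2 (1 atm), 10% Pd/C, EtOAc, rt
Reagents that add atoms: none
Why: Heterogeneous hydrogenation should saturate the disubstituted alkene while the aliphatic aldehyde and the arene survive at 1 atm.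

Step 3
Reactants: 4 (3R)-3-methyl-11-phenylundecanal
Product: 5 (4R)-4-methyl-12-phenyldodec-1-yne
Conditions: dimethyl (1-diazo-2-oxopropyl)phosphonate, K2CO3, MeOH, 0 °C to rt
Reagents that add atoms: dimethyl (1-diazo-2-oxopropyl)phosphonate, CC(=O)C(=[N+]=[N-])P(=O)(OC)OC
Why: The Ohira–Bestmann variant of the Seyferth–Gilbert homologation should convert the aldehyde into the terminal alkyne under mildly basic conditions that cannot epimerise the beta stereocentre.

Step 4
Reactants: 5 (4R)-4-methyl-12-phenyldodec-1-yne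
Product: 8 (2E,5R)-3,5-dimethyl-13-phenyltridec-2-en-1-ol, via alkenylalane 6 (not isolated), via lithium alkenylaluminate 7 (not isolated)
Conditions: AlMe3 (2 equiv), Cp2ZrCl2 (0.25 equiv), CH2Cl2, 0 °C to rt; then n-BuLi, THF, −78 °C; (CH2O)n, rt; aq. HCl work-up
Reagents that add atoms: trimethylaluminium, C[Al](C)C; paraformaldehyde (as formaldehyde), C=O
Why: Zirconium-catalysed syn-carboalumination (Negishi) should place CH3 on the internal and aluminium on the terminal alkyne carbon, and the aluminate should add to formaldehyde with retention, fixing the (E) geometry.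

Step 5
Reactants: 8 (2E,5R)-3,5-dimethyl-13-phenyltridec-2-en-1-ol
Product: 10 [(1R,2R)-2-methyl-2-[(2R)-2-methyl-10-phenyldecyl]cyclopropyl]methanol, via iodomethylzinc alkoxide 9 (not isolated)
Conditions: Zn(CH2I)2·DME (from Et2Zn and CH2I2, 2.2 equiv), (4S,5S)-2-butyl-N,N,N',N'-tetramethyl-1,3,2-dioxaborolane-4,5-dicarboxamide (1.2 equiv), CH2Cl2, −10 °C to rt
Reagents that add atoms: diiodomethane, ICI
Why: The zinc alkoxide 9 should bind the dioxaborolane (alkoxide oxygen to boron, amide carbonyl to zinc), and a second Zn(CH2I)2 should deliver CH2 through the butterfly transition state of the Simmons–Smith reaction, so that C4–C5 and C5–C6 (dioxane numbering) form in one concerted syn methylene transfer. The closest known reaction type is the ligand-controlled asymmetric Simmons–Smith cyclopropanation (Charette variant) of geraniol-type 3,3-disubstituted (E)-allylic alcohols. The three-membered ring closes in a concerted [2+1] mode on one alkene face. The relative configuration of the two new ring stereocentres follows from the (E) geometry of 8 (CH2OH cis to CH3); their absolute configuration follows from the (4S,5S) ligand, the mirror image of the ligand that converts (E)-cinnamyl alcohol into the (1S,2S)-cyclopropylmethanol, and the quaternary centre becomes C6 after the inversion in step 8. The selectivity needed is facial: the homoallylic C8 stereocentre lies outside the zinc chelate and should not compete with reagent control, and the directing hydroxyl sits on the only alkene of 8.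

Step 6
Reactants: 10 [(1R,2R)-2-methyl-2-[(2R)-2-methyl-10-phenyldecyl]cyclopropyl]methanol
Product: 12 (1R,2R)-2-methyl-2-[(2R)-2-methyl-10-phenyldecyl]cyclopropane-1-carboxylic acid, via cyclopropanecarbaldehyde 11 (not isolated)
Conditions: TEMPO (0.2 equiv), PhI(OAc)2 (2.2 equiv), MeCN/H2O (1:1), rt
Reagents that add atoms: water, O
Why: Oxoammonium oxidation of the primary alcohol to the aldehyde and of its hydrate to the acid should leave the cyclopropane and all stereocentres untouched.

Step 7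
Reactants: 12 (1R,2R)-2-methyl-2-[(2R)-2-methyl-10-phenyldecyl]cyclopropane-1-carboxylic acid; 13 (4R)-4-benzyl-1,3-oxazolidin-2-one
Product: 15 (4R)-4-benzyl-3-{(1R,2R)-2-methyl-2-[(2R)-2-methyl-10-phenyldecyl]cyclopropane-1-carbonyl}-1,3-oxazolidin-2-one, via mixed pivalic anhydride 14 (not isolated)
Conditions: t-BuCOCl, Et3N, THF, −20 °C; then LiCl, 13, −20 °C to rt
Reagents that add atoms: none
Why: The mixed pivalic anhydride should acylate the oxazolidinone nitrogen at its less hindered carbonyl (standard N-acylation), giving an imide that later serves as two-point Lewis-acid binding site and as controller for C4.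

Step 8
Reactants: 15 (4R)-4-benzyl-3-{(1R,2R)-2-methyl-2-[(2R)-2-methyl-10-phenyldecyl]cyclopropane-1-carbonyl}-1,3-oxazolidin-2-one
Product: 17 (4R)-4-benzyl-3-[(4R,6R)-4-hydroperoxy-4,6-dimethyl-14-phenyltetradecanoyl]-1,3-oxazolidin-2-one, via scandium-bound enol 16 (not isolated)
Conditions: Sc(OTf)3 (10 mol%), anhydrous H2O2 in Et2O (10 equiv), CH2Cl2, −40 to 0 °C
Reagents that add atoms: hydrogen peroxide, OO
Why: Proposed new method: two-point binding of Sc(OTf)3 to the imide carbonyls should polarise the distal C4–C6 cyclopropane bond towards the tertiary carbon, H2O2 should attack that carbon from the side opposite to C4 (SN2-like, inversion, giving the C6 configuration of the target) while the enol 16 is protonated to the CH2 group, and attack at C5 is disfavoured because only C6 can carry positive charge; the closest known reaction types are the Lewis-acid-mediated invertive perhydrolysis of 2,2-disubstituted oxetanes and epoxides and the stereospecific homo-conjugate opening of donor–acceptor cyclopropanes by heteroatom nucleophiles.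

Step 9
Reactants: 17 (4R)-4-benzyl-3-[(4R,6R)-4-hydroperoxy-4,6-dimethyl-14-phenyltetradecanoyl]-1,3-oxazolidin-2-one
Product: 18 (4R)-4-benzyl-3-[(4R,6R)-4-[(2-methoxypropan-2-yl)peroxy]-4,6-dimethyl-14-phenyltetradecanoyl]-1,3-oxazolidin-2-one
Conditions: 2-methoxypropene (3 equiv), PPTS (5 mol%), CH2Cl2, 0 °C (on crude 17)
Reagents that add atoms: 2-methoxypropene, COC(C)=C
Why: Acid-catalysed addition of the hydroperoxide to the enol ether (peroxyketal formation) should remove the acidic OOH before base chemistry and prevent its acyl transfer onto the imide.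

Step 10
Reactants: 18 (4R)-4-benzyl-3-[(4R,6R)-4-[(2-methoxypropan-2-yl)peroxy]-4,6-dimethyl-14-phenyltetradecanoyl]-1,3-oxazolidin-2-one
Product: 20 (4R)-4-benzyl-3-[(2R,4S,6R)-4-[(2-methoxypropan-2-yl)peroxy]-2,4,6-trimethyl-14-phenyltetradecanoyl]-1,3-oxazolidin-2-one, via sodium (Z)-enolate 19 (not isolated)
Conditions: NaN(SiMe3)2 (1.1 equiv), THF, −78 °C; MeI (5 equiv), −78 °C
Reagents that add atoms: iodomethane, CI
Why: Evans alkylation: the chelated (Z)-enolate should be methylated on the face opposite the benzyl group, which with the (4R) auxiliary sets C4 as (R), and at −78 °C a stabilised imide enolate is expected to leave the hindered di-tert-alkyl peroxide alone.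

Step 11
Reactants: 20 (4R)-4-benzyl-3-[(2R,4S,6R)-4-[(2-methoxypropan-2-yl)peroxy]-2,4,6-trimethyl-14-phenyltetradecanoyl]-1,3-oxazolidin-2-one
Product: 22 (2R,4S,6R)-4-[(2-methoxypropan-2-yl)peroxy]-2,4,6-trimethyl-14-phenyltetradecanoic acid, via peroxy acid 21 (not isolated)
Conditions: LiOH, H2O2, THF/H2O (3:1), 0 °C; then Na2SO3 (aq.); NaHSO4 (aq.) to pH 4
Reagents that add atoms: hydrogen peroxide, OO
Why: Hydroperoxide anion should attack the exocyclic imide carbonyl selectively, sulfite should reduce the peracid but not the dialkyl peroxyketal, and C4 should not epimerise at 0 °C.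

Step 12
Reactants: 22 (2R,4S,6R)-4-[(2-methoxypropan-2-yl)peroxy]-2,4,6-trimethyl-14-phenyltetradecanoic acid
Product: 25 methyl (4R,6S,8R)-6-[(2-methoxypropan-2-yl)peroxy]-4,6,8-trimethyl-3-oxo-16-phenylhexadecanoate, via acyl imidazole 23 (not isolated), via acylmalonic half-ester 24 (not isolated)
Conditions: 1,1'-carbonyldiimidazole, THF, rt; then Mg(O2CCH2CO2Me)2, THF, rt; cold aq. NaHSO4 work-up
Reagents that add atoms: magnesium bis(3-methoxy-3-oxopropanoate), COC(=O)CC(=O)[O-].COC(=O)CC(=O)[O-].[Mg+2]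
Why: Masamune-type homologation: the acyl imidazole should C-acylate the magnesium malonate and decarboxylate to the β-keto ester under near-neutral conditions that spare the peroxyketal and the C4 stereocentre.

Step 13
Reactants: 25 methyl (4R,6S,8R)-6-[(2-methoxypropan-2-yl)peroxy]-4,6,8-trimethyl-3-oxo-16-phenylhexadecanoate
Product: 27 methyl 2-[(3S,4R,6S)-3-hydroxy-4,6-dimethyl-6-[(2R)-2-methyl-10-phenyldecyl]-1,2-dioxan-3-yl]acetate, via hydroperoxy keto ester 26 (not isolated)
Conditions: AcOH/THF/H2O (4:2:1), rt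
Reagents that add atoms: none
Why: Mild aqueous acid should hydrolyse the peroxyketal, and the freed hydroperoxide should add to the C3 ketone (6-exo hemiketalisation) to give the anomerically stabilised axial-OH epimer at C3 under thermodynamic control, with C4 and C6 untouched.

## Compound list

1 | (R)-citronellal, (3R)-3,7-dimethyloct-6-enal | O=CC[C@H](C)CCC=C(C)C | starting material
2 | 6-phenylhex-1-ene | C=CCCCCc1ccccc1 | starting material
3 | (3R)-3-methyl-11-phenylundec-6-enal (E/Z mixture) | O=CC[C@H](C)CCC=CCCCCc1ccccc1 | intermediate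
4 | (3R)-3-methyl-11-phenylundecanal | O=CC[C@H](C)CCCCCCCCc1ccccc1 | intermediate
5 | (4R)-4-methyl-12-phenyldodec-1-yne | C#CC[C@H](C)CCCCCCCCc1ccccc1 | intermediate
6 | dimethyl[(1E,4R)-2,4-dimethyl-12-phenyldodec-1-en-1-yl]alumane | C[Al](C)/C=C(C)/C[C@H](C)CCCCCCCCc1ccccc1 | intermediate
7 | lithium butyl[(1E,4R)-2,4-dimethyl-12-phenyldodec-1-en-1-yl]dimethylaluminate | [Li+].CCCC[Al-](C)(C)/C=C(C)/C[C@H](C)CCCCCCCCc1ccccc1 | intermediate
8 | (2E,5R)-3,5-dimethyl-13-phenyltridec-2-en-1-ol | OC/C=C(C)/C[C@H](C)CCCCCCCCc1ccccc1 | intermediate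
9 | (iodomethyl){[(2E,5R)-3,5-dimethyl-13-phenyltridec-2-en-1-yl]oxy}zinc | IC[Zn]OC/C=C(C)/C[C@H](C)CCCCCCCCc1ccccc1 | intermediate
10 | [(1R,2R)-2-methyl-2-[(2R)-2-methyl-10-phenyldecyl]cyclopropyl]methanol | OC[C@@H]1C[C@@]1(C)C[C@H](C)CCCCCCCCc1ccccc1 | intermediate
11 | (1R,2R)-2-methyl-2-[(2R)-2-methyl-10-phenyldecyl]cyclopropane-1-carbaldehyde | O=C[C@@H]1C[C@@]1(C)C[C@H](C)CCCCCCCCc1ccccc1 | intermediate
12 | (1R,2R)-2-methyl-2-[(2R)-2-methyl-10-phenyldecyl]cyclopropane-1-carboxylic acid | OC(=O)[C@@H]1C[C@@]1(C)C[C@H](C)CCCCCCCCc1ccccc1 | intermediate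
13 | (4R)-4-benzyl-1,3-oxazolidin-2-one | O=C1OC[C@@H](Cc2ccccc2)N1 | starting material
14 | (1R,2R)-2-methyl-2-[(2R)-2-methyl-10-phenyldecyl]cyclopropane-1-carboxylic 2,2-dimethylpropanoic anhydride | CC(C)(C)C(=O)OC(=O)[C@@H]1C[C@@]1(C)C[C@H](C)CCCCCCCCc1ccccc1 | intermediate
15 | (4R)-4-benzyl-3-{(1R,2R)-2-methyl-2-[(2R)-2-methyl-10-phenyldecyl]cyclopropane-1-carbonyl}-1,3-oxazolidin-2-one | O=C([C@@H]1C[C@@]1(C)C[C@H](C)CCCCCCCCc2ccccc2)N3[C@H](Cc4ccccc4)COC3=O | intermediate
16 | enol tautomer of 17 (acyl C1 enol, held as its scandium chelate) | OC(=CC[C@@](C)(OO)C[C@H](C)CCCCCCCCc1ccccc1)N2[C@H](Cc3ccccc3)COC2=O | intermediate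
17 | (4R)-4-benzyl-3-[(4R,6R)-4-hydroperoxy-4,6-dimethyl-14-phenyltetradecanoyl]-1,3-oxazolidin-2-one | O=C(CC[C@@](C)(OO)C[C@H](C)CCCCCCCCc1ccccc1)N2[C@H](Cc3ccccc3)COC2=O | intermediate
18 | (4R)-4-benzyl-3-[(4R,6R)-4-[(2-methoxypropan-2-yl)peroxy]-4,6-dimethyl-14-phenyltetradecanoyl]-1,3-oxazolidin-2-one | O=C(CC[C@@](C)(OOC(C)(C)OC)C[C@H](C)CCCCCCCCc1ccccc1)N2[C@H](Cc3ccccc3)COC2=O | intermediate
19 | sodium (Z)-enolate of 18 | [Na+].[O-]/C(=C\C[C@@](C)(OOC(C)(C)OC)C[C@H](C)CCCCCCCCc1ccccc1)N2[C@H](Cc3ccccc3)COC2=O | intermediate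
20 | (4R)-4-benzyl-3-[(2R,4S,6R)-4-[(2-methoxypropan-2-yl)peroxy]-2,4,6-trimethyl-14-phenyltetradecanoyl]-1,3-oxazolidin-2-one | O=C([C@H](C)C[C@@](C)(OOC(C)(C)OC)C[C@H](C)CCCCCCCCc1ccccc1)N2[C@H](Cc3ccccc3)COC2=O | intermediate
21 | (2R,4S,6R)-4-[(2-methoxypropan-2-yl)peroxy]-2,4,6-trimethyl-14-phenyltetradecaneperoxoic acid | OOC(=O)[C@H](C)C[C@@](C)(OOC(C)(C)OC)C[C@H](C)CCCCCCCCc1ccccc1 | intermediate
22 | (2R,4S,6R)-4-[(2-methoxypropan-2-yl)peroxy]-2,4,6-trimethyl-14-phenyltetradecanoic acid | OC(=O)[C@H](C)C[C@@](C)(OOC(C)(C)OC)C[C@H](C)CCCCCCCCc1ccccc1 | intermediate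
23 | (2R,4S,6R)-1-(1H-imidazol-1-yl)-4-[(2-methoxypropan-2-yl)peroxy]-2,4,6-trimethyl-14-phenyltetradecan-1-one | O=C([C@H](C)C[C@@](C)(OOC(C)(C)OC)C[C@H](C)CCCCCCCCc1ccccc1)n2ccnc2 | intermediate
24 | (4R,6S,8R)-2-(methoxycarbonyl)-6-[(2-methoxypropan-2-yl)peroxy]-4,6,8-trimethyl-3-oxo-16-phenylhexadecanoic acid | COC(=O)C(C(O)=O)C(=O)[C@H](C)C[C@@](C)(OOC(C)(C)OC)C[C@H](C)CCCCCCCCc1ccccc1 | intermediate
25 | methyl (4R,6S,8R)-6-[(2-methoxypropan-2-yl)peroxy]-4,6,8-trimethyl-3-oxo-16-phenylhexadecanoate | COC(=O)CC(=O)[C@H](C)C[C@@](C)(OOC(C)(C)OC)C[C@H](C)CCCCCCCCc1ccccc1 | intermediate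
26 | methyl (4R,6S,8R)-6-hydroperoxy-4,6,8-trimethyl-3-oxo-16-phenylhexadecanoate | COC(=O)CC(=O)[C@H](C)C[C@@](C)(OO)C[C@H](C)CCCCCCCCc1ccccc1 | intermediate
27 | methyl 2-[(3S,4R,6S)-3-hydroxy-4,6-dimethyl-6-[(2R)-2-methyl-10-phenyldecyl]-1,2-dioxan-3-yl]acetate | COC(=O)C[C@]1(O)OO[C@@](C)(C[C@H](C)CCCCCCCCc2ccccc2)C[C@H]1C | target

## Step count and risks

Total step count: 13. Longest linear sequence: 13 steps (from 1).

Steps most likely to fail:

1. Step 8 (Proposed new method). The cyclopropane may open by ionisation to a free tertiary carbocation, which would erode the configuration at C6 and allow elimination, or the new hydroperoxide may transfer the acyl group from the imide to itself. Fallback with known chemistry, setting out from 8 and coming back at 18: Sharpless asymmetric epoxidation of 8 (Ti(OiPr)4, D-(−)-diethyl tartrate, t-BuOOH, 4 Å sieves, −20 °C; the enantiomer of the tartrate that converts geraniol into its (2S,3S)-epoxide) should give the epoxy alcohol [(2R,3R)-3-methyl-3-[(2R)-2-methyl-10-phenyldecyl]oxiran-2-yl]methanol F1, which is silylated (TBDPSCl, imidazole) to its tert-butyldiphenylsilyl ether F2. Perhydrolysis with ethereal H2O2 and catalytic H3PMo12O40 should open the epoxide at the tertiary carbon with inversion to give the β-hydroxy hydroperoxide F3. The hydroperoxide is capped with 2-methoxypropene/PPTS to give the peroxyketal F4, and n-Bu4NF frees the 1,2-diol F5. NaIO4 cleaves this to the α-peroxy aldehyde (2S,4R)-2-[(2-methoxypropan-2-yl)peroxy]-2,4-dimethyl-12-phenyldodecanal F6. A Wittig reaction with (4R)-4-benzyl-3-[2-(triphenylphosphoranylidene)acetyl]-1,3-oxazolidin-2-one gives the (E)-enoyl imide F7, and diimide (2-nitrobenzenesulfonohydrazide, Et3N) should reduce the disubstituted alkene without touching the O–O bond to give 18.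

2. Step 10. The enolate may attack the nearby O–O bond (intramolecular substitution at oxygen to an oxetane) faster than it is methylated, or facial control may be eroded. Fallback, setting out from 8 and coming back at 22, in which C4 is set by alkylating a propionyl imide with the peroxide-bearing electrophile so that no enolate is generated gamma to the peroxide: 8 is taken to aldehyde F6 as described above. F6 is reduced (NaBH4, MeOH, 0 °C) to the alcohol (2S,4R)-2-[(2-methoxypropan-2-yl)peroxy]-2,4-dimethyl-12-phenyldodecan-1-ol F8 and converted (Tf2O, 2,6-lutidine, −78 °C) into its trifluoromethanesulfonate F9. F9 alkylates the sodium enolate of (4S)-4-benzyl-3-propanoyl-1,3-oxazolidin-2-one (NaN(SiMe3)2, THF, −78 to −20 °C) to give the imide (4S)-4-benzyl-3-[(2R,4S,6R)-4-[(2-methoxypropan-2-yl)peroxy]-2,4,6-trimethyl-14-phenyltetradecanoyl]-1,3-oxazolidin-2-one F10. LiOH/H2O2 then gives 22.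

3. Step 1. The trisubstituted alkene may turn over slowly, with self-metathesis of 2 and double-bond migration competing. Fallback, setting out from 1 and coming back at 3: 1 is converted (HC(OMe)3, TsOH, MeOH) into the dimethyl acetal (3R)-1,1-dimethoxy-3,7-dimethyloct-6-ene F11. Ozonolysis (O3, CH2Cl2, −78 °C; PPh3) gives the aldehyde (4R)-6,6-dimethoxy-4-methylhexanal F12. A Wittig reaction with the ylide from (5-phenylpentyl)triphenylphosphonium bromide and NaN(SiMe3)2 gives the alkene (3R,6Z)-1,1-dimethoxy-3-methyl-11-phenylundec-6-ene F13, and aqueous acid (TsOH, acetone/H2O) frees aldehyde 3 as its (Z) isomer, which step 2 saturates all the same.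

## Further compounds

F1 | step 8 | [(2R,3R)-3-methyl-3-[(2R)-2-methyl-10-phenyldecyl]oxiran-2-yl]methanol | OC[C@H]1O[C@]1(C)C[C@H](C)CCCCCCCCc1ccccc1
F2 | step 8 | tert-butyl{[(2R,3R)-3-methyl-3-[(2R)-2-methyl-10-phenyldecyl]oxiran-2-yl]methoxy}diphenylsilane | CC(C)(C)[Si](OC[C@H]1O[C@]1(C)C[C@H](C)CCCCCCCCc2ccccc2)(c3ccccc3)c4ccccc4
F3 | step 8 | (2R,3S,5R)-1-[(tert-butyldiphenylsilyl)oxy]-3-hydroperoxy-3,5-dimethyl-13-phenyltridecan-2-ol | CC(C)(C)[Si](OC[C@@H](O)[C@@](C)(OO)C[C@H](C)CCCCCCCCc1ccccc1)(c2ccccc2)c3ccccc3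
F4 | step 8 | (2R,3S,5R)-1-[(tert-butyldiphenylsilyl)oxy]-3-[(2-methoxypropan-2-yl)peroxy]-3,5-dimethyl-13-phenyltridecan-2-ol | CC(C)(C)[Si](OC[C@@H](O)[C@@](C)(OOC(C)(C)OC)C[C@H](C)CCCCCCCCc1ccccc1)(c2ccccc2)c3ccccc3
F5 | step 8 | (2R,3S,5R)-3-[(2-methoxypropan-2-yl)peroxy]-3,5-dimethyl-13-phenyltridecane-1,2-diol | OC[C@@H](O)[C@@](C)(OOC(C)(C)OC)C[C@H](C)CCCCCCCCc1ccccc1
F6 | step 8 | (2S,4R)-2-[(2-methoxypropan-2-yl)peroxy]-2,4-dimethyl-12-phenyldodecanal | O=C[C@@](C)(OOC(C)(C)OC)C[C@H](C)CCCCCCCCc1ccccc1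
F7 | step 8 | (4R)-4-benzyl-3-[(2E,4S,6R)-4-[(2-methoxypropan-2-yl)peroxy]-4,6-dimethyl-14-phenyltetradec-2-enoyl]-1,3-oxazolidin-2-one | O=C(/C=C/[C@@](C)(OOC(C)(C)OC)C[C@H](C)CCCCCCCCc1ccccc1)N2[C@H](Cc3ccccc3)COC2=O
F8 | step 10 | (2S,4R)-2-[(2-methoxypropan-2-yl)peroxy]-2,4-dimethyl-12-phenyldodecan-1-ol | OC[C@@](C)(OOC(C)(C)OC)C[C@H](C)CCCCCCCCc1ccccc1
F9 | step 10 | (2S,4R)-2-[(2-methoxypropan-2-yl)peroxy]-2,4-dimethyl-12-phenyldodecyl trifluoromethanesulfonate | FC(F)(F)S(=O)(=O)OC[C@@](C)(OOC(C)(C)OC)C[C@H](C)CCCCCCCCc1ccccc1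
F10 | step 10 | (4S)-4-benzyl-3-[(2R,4S,6R)-4-[(2-methoxypropan-2-yl)peroxy]-2,4,6-trimethyl-14-phenyltetradecanoyl]-1,3-oxazolidin-2-one | O=C([C@H](C)C[C@@](C)(OOC(C)(C)OC)C[C@H](C)CCCCCCCCc1ccccc1)N2[C@@H](Cc3ccccc3)COC2=O
F11 | step 1 | (3R)-1,1-dimethoxy-3,7-dimethyloct-6-ene | COC(OC)C[C@H](C)CCC=C(C)C
F12 | step 1 | (4R)-6,6-dimethoxy-4-methylhexanal | COC(OC)C[C@H](C)CCC=O
F13 | step 1 | (3R,6Z)-1,1-dimethoxy-3-methyl-11-phenylundec-6-ene | COC(OC)C[C@H](C)CC/C=C\CCCCc1ccccc1
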